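**Plan**
- Retrosynthesis: after removal of the two O-benzyl groups, the C7'–C1' bond (ring S to its benzylic CH2) and the C8'–C9' bond (methyl) are cut together, leaving an (R)-3-methyl-4-arylbut-1-ene and a syringyl bromide. The butene is then cut at C8'=C7' (methylenation) and at C8–C9 (methyl), back to eugenol.
- Enabling feature: each half of the target is an aryl–CH2–CH(CH3) unit (ring G–C7–C8(C9) and ring S–C7'–C8'(C9')), that is, a terminal alkene that has gained methyl at its inner carbon and a carbon group at its terminus. Eugenol already is ring G–C7–CH=CH2.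
- Forward: no ring is formed. The chain grows linearly on ring G (benzylation, methylalumination–oxidation, oxidation to the aldehyde, methylenation), then a second methylalumination with in-flask arylation by the ring S bromide, then hydrogenolysis.
- Stereochemistry: C8 (R) and C8' (S) are set in two separate catalyst-controlled methylaluminations with the same antipode, (−)-bis(1-neomenthylindenyl)zirconium dichloride, (−)-(NMI)2ZrCl2. The same alkene face is used each time, which gives the meso-like (8R,8'S) pattern. C8 is polished by lipase acetylation.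

Key step: step 6

Remark on the chemistry: the face preference of (−)-(NMI)2ZrCl2 known for unbranched 1-alkenes is assumed to hold for the allylically branched alkene of the key step, and the lipase treatment in step 2 is counted as part of the purification of that step.

**Step 1**
Reactants: 1 eugenol; 2 benzyl bromide
Product: 3 4-allyl-1-benzyloxy-2-methoxybenzene
Conditions: BnBr, K2CO3, acetone, reflux
Reagents that add atoms: benzyl bromide, BrCc1ccccc1
Why: Williamson ether synthesis, in which the phenoxide of eugenol displaces bromide, and the benzyl ether masks the acidic phenol from Me3Al and from the bases used later.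

**Step 2**
Reactants: 3 4-allyl-1-benzyloxy-2-methoxybenzene; 4 trimethylaluminium
Product: 6 (R)-3-(4-benzyloxy-3-methoxyphenyl)-2-methylpropan-1-ol, via primary alkylalane 5 (not isolated)
Conditions: Me3Al (2.5 equiv), (−)-(NMI)2ZrCl2 (5 mol %), methylaluminoxane (MeAlO)n, CH2Cl2, 0 to 23 °C; O2, 0 to 23 °C; aq. NaOH; then Amano PS lipase, vinyl acetate, THF, 23 °C, run until the residual (S)-alcohol is acetylated; chromatography
Reagents that add atoms: trimethylaluminium, C[Al](C)C; dioxygen, O=O
Why: Zirconium-catalysed asymmetric carboalumination of a terminal alkene (ZACA reaction) with oxidation of the C–Al bond by O2, in which the chiral methylzirconocene cation puts methyl on the inner carbon and the metal on the terminus, the (−)-antipode being the one that gives (R)-2-methylalkan-1-ols and so setting C8 as (R), while the lipase, which acetylates the (S)-alcohol faster, clears the minor enantiomer.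

**Step 3**
Reactants: 6 (R)-3-(4-benzyloxy-3-methoxyphenyl)-2-methylpropan-1-ol
Product: 7 (R)-3-(4-benzyloxy-3-methoxyphenyl)-2-methylpropanal
Conditions: Dess–Martin periodinane, NaHCO3, CH2Cl2, 0 to 23 °C; crude aldehyde used at once
Reagents that add atoms: none
Why: Dess–Martin oxidation of a primary alcohol under buffered, amine-free conditions, so that the stereocentre C8 next to the new carbonyl group is not enolised.

**Step 4**
Reactants: 7 (R)-3-(4-benzyloxy-3-methoxyphenyl)-2-methylpropanal
Product: 8 (R)-1-benzyloxy-2-methoxy-4-(2-methylbut-3-en-1-yl)benzene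
Conditions: Ph3PCH3Br (1.5 equiv), KN(SiMe3)2 (1.4 equiv), THF, 0 °C; then 7, −78 to 0 °C
Reagents that add atoms: methyltriphenylphosphonium bromide, C[P+](c1ccccc1)(c1ccccc1)c1ccccc1.[Br-]
Why: Wittig methylenation, in which the non-stabilised ylide, kept free of excess base, adds to the aldehyde at low temperature faster than it deprotonates the α-position, so C8 passes unchanged into the allylic position of the alkene.

**Step 5**
Reactants: 9 4-bromo-2,6-dimethoxyphenol; 2 benzyl bromide
Product: 10 2-benzyloxy-5-bromo-1,3-dimethoxybenzene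
Conditions: BnBr, K2CO3, DMF, 60 °C
Reagents that add atoms: benzyl bromide, BrCc1ccccc1
Why: Williamson ether synthesis on a hindered but acidic 2,6-dimethoxyphenol, with warm DMF overcoming the two ortho methoxy groups.

**Step 6**
Reactants: 8 (R)-1-benzyloxy-2-methoxy-4-(2-methylbut-3-en-1-yl)benzene; 4 trimethylaluminium; 10 2-benzyloxy-5-bromo-1,3-dimethoxybenzene
Product: 13 2-benzyloxy-5-[(2S,3R)-4-(4-benzyloxy-3-methoxyphenyl)-2,3-dimethylbutyl]-1,3-dimethoxybenzene, via primary alkylalane 11 (not isolated), via alkylzinc triflate 12 (not isolated)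
Conditions: Me3Al (3 equiv), (−)-(NMI)2ZrCl2 (10 mol %), methylaluminoxane (MeAlO)n, CH2Cl2, 0 to 23 °C; volatiles removed in vacuo; Zn(OTf)2 (1.2 equiv), DMF, 70 °C; then 10 (2 equiv), Pd(P(t-Bu)3)2 (5 mol %), DMF, 23 to 60 °C
Reagents that add atoms: trimethylaluminium, C[Al](C)C; 2-benzyloxy-5-bromo-1,3-dimethoxybenzene, COc1cc(Br)cc(OC)c1OCc1ccccc1
Why: Proposed new method: the methylzirconocene cation (tetravalent zirconium) formed from (−)-(NMI)2ZrCl2, Me3Al and methylaluminoxane should insert the C8'=C7' alkene of 8 with methyl going to the inner carbon C8' (the C8'–C9' bond) and the metal to C7', Zr-to-Al exchange giving alane 11; Zn(OTf)2 then moves the primary alkyl group to zinc (12), which transmetalates to the arylpalladium bromide (divalent palladium) formed from 10 and zerovalent palladium, and reductive elimination forms the C7'–C1' bond. The closest known reaction type is the zirconium-catalysed asymmetric methylalumination of unbranched 1-alkenes followed in the same flask by Zn(OTf)2-mediated, palladium-catalysed cross-coupling of the alkylalane; new here is an alkene whose allylic carbon is branched and stereogenic, together with an aryl bromide as the electrophile. No ring is closed. The new stereocentre C8' is set by the catalyst: the (−)-antipode, which gives (R)-2-methylalkan-1-ols from 1-alkenes, should deliver methyl to the same alkene face here, and with the changed CIP ranks this reads (2R,3R) in 11 and 12 and (S) at C8' in 13. The step needs face selectivity, which rests on the catalyst antipode with C8 acting only as a matched or mismatched partner, regioselectivity, which follows from zirconium preferring the unhindered terminal carbon, and freedom from β-hydride transfer or double-bond migration (which would erase C8), which the bulky neomenthylindenyl ligands and the chlorinated solvent are meant to secure. The excess of 10 absorbs any methyl transfer from residual methylaluminium species during the coupling.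

**Step 7**
Reactants: 13 2-benzyloxy-5-[(2S,3R)-4-(4-benzyloxy-3-methoxyphenyl)-2,3-dimethylbutyl]-1,3-dimethoxybenzene
Product: 14 4-[(2S,3R)-4-(4-hydroxy-3-methoxyphenyl)-2,3-dimethylbutyl]-2,6-dimethoxyphenol
Conditions: H2 (1 atm), Pd/C (10 % Pd), EtOAc/MeOH, 23 °C
Reagents that add atoms: none
Why: Catalytic hydrogenolysis of both benzyl aryl ethers over palladium on carbon, to which the saturated chain, the methyl ethers and the two non-epimerisable stereocentres are inert.

**Compound list**
1 | eugenol (4-allyl-2-methoxyphenol) | C=CCc1ccc(O)c(OC)c1 | starting material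
2 | benzyl bromide | BrCc1ccccc1 | starting material
3 | 4-allyl-1-benzyloxy-2-methoxybenzene | C=CCc1ccc(OCc2ccccc2)c(OC)c1 | intermediate
4 | trimethylaluminium | C[Al](C)C | starting material
5 | dimethyl[(R)-3-(4-benzyloxy-3-methoxyphenyl)-2-methylpropyl]aluminium | COc1cc(C[C@@H](C)C[Al](C)C)ccc1OCc1ccccc1 | intermediate
6 | (R)-3-(4-benzyloxy-3-methoxyphenyl)-2-methylpropan-1-ol | COc1cc(C[C@@H](C)CO)ccc1OCc1ccccc1 | intermediate
7 | (R)-3-(4-benzyloxy-3-methoxyphenyl)-2-methylpropanal | COc1cc(C[C@@H](C)C=O)ccc1OCc1ccccc1 | intermediate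
8 | (R)-1-benzyloxy-2-methoxy-4-(2-methylbut-3-en-1-yl)benzene | COc1cc(C[C@@H](C)C=C)ccc1OCc1ccccc1 | intermediate
9 | 4-bromo-2,6-dimethoxyphenol | COc1cc(Br)cc(OC)c1O | starting material
10 | 2-benzyloxy-5-bromo-1,3-dimethoxybenzene | COc1cc(Br)cc(OC)c1OCc1ccccc1 | intermediate
11 | dimethyl[(2R,3R)-4-(4-benzyloxy-3-methoxyphenyl)-2,3-dimethylbutyl]aluminium | COc1cc(C[C@@H](C)[C@@H](C)C[Al](C)C)ccc1OCc1ccccc1 | intermediate
12 | [(2R,3R)-4-(4-benzyloxy-3-methoxyphenyl)-2,3-dimethylbutyl]zinc trifluoromethanesulfonate | COc1cc(C[C@@H](C)[C@@H](C)C[Zn]OS(=O)(=O)C(F)(F)F)ccc1OCc1ccccc1 | intermediate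
13 | 2-benzyloxy-5-[(2S,3R)-4-(4-benzyloxy-3-methoxyphenyl)-2,3-dimethylbutyl]-1,3-dimethoxybenzene | COc1cc(C[C@@H](C)[C@@H](C)Cc2cc(OC)c(OCc3ccccc3)c(OC)c2)ccc1OCc1ccccc1 | intermediate
14 | 4-[(2S,3R)-4-(4-hydroxy-3-methoxyphenyl)-2,3-dimethylbutyl]-2,6-dimethoxyphenol | COc1cc(C[C@@H](C)[C@@H](C)Cc2cc(OC)c(O)c(OC)c2)ccc1O | target

**Totals**
Total step count: 7. Longest linear sequence: 6 steps (steps 1, 2, 3, 4, 6 and 7).

**Steps most likely to fail**

Step 6. The methylzirconation may be slow or poorly face-selective on an alkene whose allylic carbon is branched and stereogenic (mismatched pairing with C8, competing hydrometalation, or double-bond migration that erases C8). Methyl transfer may also compete with alkyl transfer in the coupling. The fallback uses known chemistry, sets out from aldehyde 7 and comes back at 13. Corey–Fuchs homologation (CBr4, PPh3, Zn, CH2Cl2) should turn 7 into the dibromoalkene (R)-1-benzyloxy-4-(4,4-dibromo-2-methylbut-3-en-1-yl)-2-methoxybenzene F1, and n-BuLi (THF, −78 °C) then gives the terminal alkyne (R)-1-benzyloxy-2-methoxy-4-(2-methylbut-3-yn-1-yl)benzene F2. Zirconium-catalysed syn-methylalumination of the alkyne (Me3Al, Cp2ZrCl2, CH2Cl2) should give the alkenylalane dimethyl[(1E,3R)-4-(4-benzyloxy-3-methoxyphenyl)-2,3-dimethylbut-1-en-1-yl]aluminium F3. This is coupled in the same flask with bromide 10 (Pd(P(t-Bu)3)2, ZnCl2 as co-catalyst, THF) to the trisubstituted alkene 2-benzyloxy-5-[(1E,3R)-4-(4-benzyloxy-3-methoxyphenyl)-2,3-dimethylbut-1-en-1-yl]-1,3-dimethoxybenzene F4, so the same two bonds are formed. Asymmetric hydrogenation of F4 with a chiral iridium phosphine–oxazoline catalyst, [Ir(cod)(PHOX)]B(ArF)4 (H2, CH2Cl2), then sets C8' and gives 13. The ligand antipode is chosen by screening, and the benzyl ethers survive homogeneous hydrogenation.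

Step 2. Methyl transfer to an unbranched allylarene is only moderately enantioselective, and the lipase polish may not clear the minor enantiomer at an acceptable recovery. The fallback sets out from 3 and comes back at 6 by auxiliary control. Hydroboration–oxidation (9-BBN, THF; H2O2, NaOH) should give 3-(4-benzyloxy-3-methoxyphenyl)propan-1-ol F5, and oxidation (TEMPO, PhI(OAc)2, MeCN/H2O) gives 3-(4-benzyloxy-3-methoxyphenyl)propanoic acid F6. Activation as the mixed anhydride (pivaloyl chloride, Et3N) and acylation of lithiated (R)-4-benzyloxazolidin-2-one give the imide (R)-4-benzyl-3-[3-(4-benzyloxy-3-methoxyphenyl)propanoyl]oxazolidin-2-one F7. Evans methylation (NaN(SiMe3)2, MeI, THF, −78 °C) gives (R)-4-benzyl-3-[(R)-3-(4-benzyloxy-3-methoxyphenyl)-2-methylpropanoyl]oxazolidin-2-one F8, with the methyl entering opposite the auxiliary benzyl group and the diastereomers separable. Reductive removal of the auxiliary with LiBH4 (THF, MeOH) gives 6.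

Step 4. Enolisation of the α-branched aldehyde by the ylide, or during handling between steps 3 and 4, may erode C8. The fallback sets out from 3 and comes back at 8 without passing through a carbonyl compound. Cross-metathesis of 3 with (E)-1,4-dibromobut-2-ene (second-generation Hoveyda–Grubbs catalyst, CH2Cl2, 40 °C) should give the allylic bromide (E)-1-benzyloxy-4-(4-bromobut-2-en-1-yl)-2-methoxybenzene F9. Copper-catalysed asymmetric allylic alkylation with MeMgBr (CuBr·SMe2, Taniaphos, CH2Cl2, −75 °C) then delivers methyl to the γ-carbon in the SN2′ sense and gives 8 directly. The ligand antipode that gives the (R)-alkene is to be assigned on the first run.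

**Further compounds**
F1 | step 6 | (R)-1-benzyloxy-4-(4,4-dibromo-2-methylbut-3-en-1-yl)-2-methoxybenzene | COc1cc(C[C@@H](C)C=C(Br)Br)ccc1OCc1ccccc1
F2 | step 6 | (R)-1-benzyloxy-2-methoxy-4-(2-methylbut-3-yn-1-yl)benzene | COc1cc(C[C@@H](C)C#C)ccc1OCc1ccccc1
F3 | step 6 | dimethyl[(1E,3R)-4-(4-benzyloxy-3-methoxyphenyl)-2,3-dimethylbut-1-en-1-yl]aluminium | COc1cc(C[C@@H](C)/C(C)=C/[Al](C)C)ccc1OCc1ccccc1
F4 | step 6 | 2-benzyloxy-5-[(1E,3R)-4-(4-benzyloxy-3-methoxyphenyl)-2,3-dimethylbut-1-en-1-yl]-1,3-dimethoxybenzene | COc1cc(C[C@@H](C)/C(C)=C/c2cc(OC)c(OCc3ccccc3)c(OC)c2)ccc1OCc1ccccc1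
F5 | step 2 | 3-(4-benzyloxy-3-methoxyphenyl)propan-1-ol | COc1cc(CCCO)ccc1OCc1ccccc1
F6 | step 2 | 3-(4-benzyloxy-3-methoxyphenyl)propanoic acid | COc1cc(CCC(=O)O)ccc1OCc1ccccc1
F7 | step 2 | (R)-4-benzyl-3-[3-(4-benzyloxy-3-methoxyphenyl)propanoyl]oxazolidin-2-one | COc1cc(CCC(=O)N2[C@H](Cc3ccccc3)COC2=O)ccc1OCc1ccccc1
F8 | step 2 | (R)-4-benzyl-3-[(R)-3-(4-benzyloxy-3-methoxyphenyl)-2-methylpropanoyl]oxazolidin-2-one | COc1cc(C[C@@H](C)C(=O)N2[C@H](Cc3ccccc3)COC2=O)ccc1OCc1ccccc1
F9 | step 4 | (E)-1-benzyloxy-4-(4-bromobut-2-en-1-yl)-2-methoxybenzene | COc1cc(C/C=C/CBr)ccc1OCc1ccccc1
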